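The runs stem from a simulated flask with constants of no real substance, and the scatter is random.

Monday's flask held more target than Saturday's at 60.0 min, 47.5% against 29.1%, so I first asked how much target a charge of nucleophile can pay for.

| flask | electrophile | nucleophile | remark | time |
|---|---|---|---|---|
| Saturday's | 0.10 M | 0.10 M | run made earlier |  |
| Tuesday's | 0.10 M | 0.14 M | run made earlier |  |
| Monday's | 0.10 M | 0.22 M | run made earlier |  |
| Friday's | 0.20 M | 0.10 M | run made earlier |  |
| dawn | 0.10 M | 0.100 M | one stirred flow tank at steady state, fed with the mixture as stated, mean residence time 1.0 h |  |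
| winter | 0.10 M (fed, over 0.800 h) | 0.100 M | all but electrophile at the start; electrophile goes in evenly over 0.800 h, the run ends at 1.0 h | 1.0 h |
| spring | 0.10 M | 0.100 M | a closed flask charged with all of it at once and left for 1.0 h | 1.0 h |
| dusk | 0.10 M | 0.100 M (fed, over 0.800 h) | all but nucleophile at the start; nucleophile goes in evenly over 0.800 h, the run ends at 1.0 h | 1.0 h |

| run | time / min | target / % | electrophile / % |
|---|---|---|---|
| Saturday's | 8.00 | 21.5 | 12.7 |
| Saturday's | 15.0 | 24.8 | 6.4 |
| Saturday's | 25.0 | 26.3 | 2.5 |
| Saturday's | 30.0 | 27.1 | 2.3 |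
| Saturday's | 40.0 | 27.5 | 0.9 |
| Saturday's | 50.0 | 28.2 | 0.6 |
| Saturday's | 60.0 | 29.1 | 0.2 |
| Tuesday's | 10.0 | 29.8 | 7.7 |
| Tuesday's | 20.0 | 33.1 | 2.7 |
| Tuesday's | 30.0 | 35.4 | 1.4 |
| Tuesday's | 40.0 | 36.0 | 0.9 |
| Tuesday's | 50.0 | 36.3 | 0.7 |
| Tuesday's | 60.0 | 34.7 | 0.5 |
| Tuesday's | 80.0 | 35.8 | 0 |
| Monday's | 4.00 | 34.4 | 17.2 |
| Monday's | 12.0 | 44.0 | 4.2 |
| Monday's | 20.0 | 47.2 | 1.5 |
| Monday's | 30.0 | 46.8 | 0 |
| Monday's | 40.0 | 47.4 | 0 |
| Monday's | 60.0 | 47.5 | 0 |
| Monday's | 80.0 | 47.0 | 0.4 |
| Friday's | 6.00 | 12.9 | 10.2 |
| Friday's | 10.0 | 13.8 | 5.8 |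
| Friday's | 20.0 | 16.2 | 3.0 |
| Friday's | 40.0 | 17.2 | 0.9 |
| Friday's | 80.0 | 17.9 | 0 |

(standard deviation of a reading: 0.5 percentage points)

- the stated concentrations are those of everything mixed, before any reaction; amounts are the same in each set-up
- the feed brings no volume worth counting
- the earlier runs were made in a closed, stirred flask

1. the set-up with the highest amount of target at the outlet or at the end, in percent of the electrophile put in ("none" if the first two lie within 2 percentage points) (dawn / winter / spring / dusk / none)
2. amount of target at the outlet or at the end, in percent of the electrophile put in, dawn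
3. amount of target at the outlet or at the end, in percent of the electrophile put in, winter
4. amount of target at the outlet or at the end, in percent of the electrophile put in, spring
5. amount of target at the outlet or at the end, in percent of the electrophile put in, dusk

I read the price from Saturday's run. Target gained per minute, divided by the mean electrophile in that stretch, is a pseudo-first-order rate, and I took it to follow the nucleophile present. Treating the early electrophile curve as second order gave a mean of 30.0%. After that I summed the readings:

early rate f = 21.5% / (30.0% × 8.00 min) = 0.0895 min⁻¹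

late rate g = (29.1% − 21.5%) / 1.51 min = 0.0504 min⁻¹

So on this reading the nucleophile fell by a factor R = 1.78 while mean target, as a fraction of the charge, rose from p = 10.8% to q = 25.3%. With ν nucleophile spent per target and equal charges:

ν = (R − 1) / (Rq − p) = 2.27

This is a scattered reading, and nucleophile goes in whole units, so I took two per target:

ceiling = 0.100 M / (two × 0.10 M) = 50.0%

This is the nucleophile ceiling, the target a charge of nucleophile can pay for at two per target, in percent of the electrophile put in.

The extremes were then plain. Spring is Saturday's flask again, near 29.1%. At the other extreme I pictured a feed so slow that electrophile meets nucleophile and not itself, and there target stands at the ceiling, 50.0%. Winter's 0.800 h feed is longer than the 8.00 min in which Saturday's electrophile fell to 12.7%, so I placed winter above spring. But the nucleophile falls as target forms, so I placed winter below the ceiling and committed to the midpoint, 39.6%.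

The forecast, higher than mine for winter, gave dawn 41%, winter 50%, spring 29%, dusk 10%, and said “Winter is best”.

The flask gave dawn 30.6%, winter 38.4%, spring 28.6%, dusk 8.56%, so winter led.

    electrophile + nucleophile ⇌ acid set free + target (K = 0.339, k = 0.0211 L mol⁻¹ s⁻¹)
    nucleophile + acid set free ⇌ protonated nucleophile, settled at all times (K = 51400 L mol⁻¹)
    nucleophile ⇌ dormant form (K = 0.206, k = 0.00116 s⁻¹)
    2 electrophile → self-condensation product (k = 0.0509 L mol⁻¹ s⁻¹)

At the end of winter, protonated nucleophile stood at 0.0384 M beside 0.0384 M of target. Winter reached 76.8% of its ceiling. The same flask with 0.040 M of nucleophile has a ceiling of 20.0%, and it gave 16.4%, which is 82.0% of that ceiling, with 15% of its nucleophile still unbound.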